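(The numbers in the tables come from a simulation for substances that don't exist, and the scatter is random.)

Molar per hour was the unit I wanted from these runs, since a charge divided by a rate in it is a time.

the same everywhere: enzyme 0.10 mM

| run | starting material | second substrate | remark | time |
|---|---|---|---|---|
| south-west | 0.090 M | 0.27 M | run made earlier |  |
| east | 0.36 M | 0.27 M | run made earlier |  |
| north | 0.18 M | 0.41 M | run made earlier |  |
| flask | 0.18 M | 0.270 M |  | 12 h |

| run | time / h | target / % |
|---|---|---|
| south-west | 0.500 | 58.6 |
| south-west | 1.00 | 80.6 |
| south-west | 2.00 | 80.7 |
| south-west | 4.00 | 76.9 |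
| south-west | 6.00 | 74.1 |
| south-west | 12.0 | 74.4 |
| east | 0.500 | 21.5 |
| east | 1.00 | 37.3 |
| east | 2.00 | 53.0 |
| east | 4.00 | 57.6 |
| east | 6.00 | 56.3 |
| east | 12.0 | 55.8 |
| north | 0.500 | 47.5 |
| north | 1.33 | 83.4 |
| north | 2.50 | 79.2 |
| north | 6.00 | 74.0 |
| north | 12.0 | 74.7 |

(each reading ± 1 percentage point)



1. time up to 12 h at which target stands highest
2. the amount of target, in percent of the starting material charged, at that time

First readings gave early rates of 0.105 M/h in the south-west run and 0.155 M/h in the east run, both at the flask's 0.270 M of second substrate, so the rate rose less steeply than the charge and was levelling off towards zero order in starting material. I therefore took as my first time the charge over the early rate, τ, which a levelling rate makes straight in the charge: from 0.853 h south-west and 2.33 h east, the flask came to 1.34 h, the clearing time.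

My second time was θ, the half-time of the fall to plateau, which the south-west readings put roughly at 1.50 h. An overshoot of 6.3 percentage points at τ/θ = 0.569 south-west and 1.8 points at 1.55 east placed the flask, at 0.893, between them. East's highest reading stood at 1.72 τ, so I expected the flask's peak near 2.31 h, later than the forecast's 1.9 h.

The forecast, holding that “Rate therefore saturates in starting material”, gave 1.9 h (1.4 h to 2.7 h) and 76% (71% to 81%).

The flask stood highest at 2.29 h, with 80.1% target.

    starting material + enzyme ⇌ starting complex (K = 41.0 /M, k = 1100 /M/min)
    second substrate + starting complex ⇌ ternary complex (K = 1.80 /M, k = 9800 /M/min)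
    ternary complex → enzyme + target (k = 110 /min)
    target ⇌ isomer of the product (K = 0.360, k = 0.00340 /min)

That time was 1.71 τ, and the flask then held 2.85% of its starting material and 17.0% as isomer of the product. Taking the rate as proportional to enzyme, 4.0 × 10⁻⁴ M of enzyme put τ at 0.336 h, which is 0.374 of the 0.899 h relaxation half-life of target and isomer of the product, and that neighbour flask reached 91.0%.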